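The constants are assumed; the flask was simulated.

The target is made from the substrate by fresh carrier, which turns into spent carrier. Each flask starts with its carrier as spent carrier, so target appears as the salt in the second phase restores fresh carrier.

    substrate + fresh carrier → target + spent carrier (k1 = 2.0 M⁻¹ h⁻¹)
    crystals ⇌ target, rate k2*(cs2 - [target]) while solid is left; crystals form when [target] > cs2 (cs2 = 0.34 M, k2 = 7.2 h⁻¹)
    target → over-reaction product (k3 = 7.1 × 10⁻⁵ h⁻¹)
    spent carrier + salt in the second phase ⇌ fresh carrier + spent salt in the second phase (K4 = 0.50, k4 = 0.33 M⁻¹ h⁻¹)

the same everywhere: salt in the second phase 1.40 M; spent carrier 38 mM; time 20 h; volume of the second phase over the first 2.0
- south-west: substrate 0.040 M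
- north: substrate 0.12 M
- north-west: substrate 0.40 M
- south-east: substrate 1.0 M
- north-east: substrate 3.0 M

- for target the crystals are counted in
- in the second phase: salt in the second phase, spent salt in the second phase; everything else is in the first
- charges count per volume of the first phase; a concentration in a rate is the amount of a species over the volume of its own phase; every rate counts per litre of the first phase
- as a solid, counted per litre of solution: crystals
- the concentration of target that is asked is that of its free form alone
- "hardly changes" means that all values lie within two and a half points (for a concentration: within two and a half percent of the largest)
- run time (south-west): 20 h

1. [target] (only what is free in solution, in the first phase) at the end for south-west, north, north-west, south-east, north-east, in this order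
2. the course of these numbers from the first flask to the last (falls all the way / falls, then rises / hardly changes / rises all the way / rises, then falls)

We follow the carrier round its two stations and begin with two extreme versions of the flask that can be solved by hand. In the first, substrate is so abundant that fresh carrier is used the moment it appears. The carrier then stands as spent carrier, and the regeneration step is the rate-limiting step. The salt counts in its own phase, so its charge is divided by the volume ratio, which gives 0.700 M. The pace of regeneration is therefore 0.00878 M h⁻¹. Over the run time this gives 0.176 M, and this amount is the regeneration ceiling: the forward rate of regeneration with the carrier charge wholly spent and the salt at its charge, multiplied by the time.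

In the second version, regeneration is instantaneous and the carrier stands as fresh carrier. The substrate then falls in a pseudo-first-order way, and a share 78.1% of it is converted in the run time. For the south-west flask that share of the charge comes to 0.0313 M.

The real flask has both stations in series, so we place each flask below the smaller of its two figures. Per unit of carrier, and with the salt at its charge, the stations run equally fast at a substrate level of 0.115 M, close to the charge of the north flask. In the north-west flask, the share of the charge, 0.313 M, is more than the ceiling, so from there on the ceiling is the figure that counts. We therefore commit to a row that rises and flattens beneath the ceiling. The ceiling is lower than the solubility, so we expect no crystals in the run. The half-life of dissolved target by over-reaction, 410 d, is long against the run time, so we set that step aside.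

The forecast gives 0.028 M, 0.078 M, 0.18 M, 0.26 M and 0.3 M, in a course that rises all the way, and it took “the carrier regeneration as the bottleneck”. We share that bottleneck for the concentrated flasks but differ on its size: the forecast's last value is higher than our ceiling.

The simulation gives 0.0249 M, 0.0614 M, 0.116 M, 0.143 M and 0.157 M, in a course that rises all the way.

The north-east flask reads 89.2% of the ceiling, with 96.6% of its carrier charge as spent carrier at the end. The south-east flask, the second case, reads 81.2% of the same ceiling, with 89.5% as spent carrier. The largest single effect shown on the north-east reading is its hour: at 200 h instead of 20 h, that flask holds 0.340 M of free target against 0.157 M. By then, crystals in the north-east flask stand at 20.7% of the substrate charged.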